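**Assumption:** (R)-(−)-norepinephrine (free base or bitartrate) and tert-butyl 2-methylbut-3-en-2-yl carbonate are bought as catalogue materials; the target is the (2S)-flavan encoded in the SMILES.

## Retrosynthetic overview

1. Kazinol B ⇐ one-pot aromatic Claisen of a 3′-O-(1,1-dimethylallyl) ether (gives the 2′-prenyl group) and 7-O-demethylation of flavan 10.
2. Flavan pyran ring (C3–C4 bond) ⇐ anodic nitrogen deletion with ring contraction of the 2-aryl-tetrahydro-1,4-benzoxazepine 9.
3. Benzoxazepine ⇐ lactam 6 by intramolecular SNAr of the carbinol oxygen (forms O1–C8a) ⇐ amide 3 from (R)-norepinephrine and 2-fluoro-4-methoxybenzoic acid.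
4. B-ring dimethylpyran ⇐ prenal annulation of the catechol at 4′-O/C5′, directly after amide formation.
5. Ring order: B-ring pyran → oxazepinone → chroman (by contraction). C2 is the norepinephrine carbinol carbon and none of its bonds is broken; (R)-carbinol corresponds to (2S)-flavan only through the CIP priority change when N is replaced by C.

## Route

**Step 1**
Reactants: 1, (R)-norepinephrine; 2, 2-fluoro-4-methoxybenzoic acid
Product: 3, N-[(2R)-2-(3,4-dihydroxyphenyl)-2-hydroxyethyl]-2-fluoro-4-methoxybenzamide
Conditions: EDC·HCl, HOBt, iPr2NEt, DMF, 0 °C → rt, Ar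
Reagents that add atoms: 2-fluoro-4-methoxybenzoic acid (2), COc1ccc(C(=O)O)c(F)c1
Why: Carbodiimide/HOBt amide coupling is selective for the primary amine over the phenols and the alcohol (any aryl ester is cleaved on NaHCO3 work-up), leaves the carbinol stereocentre untouched, and the aroyl group both masks nitrogen and carries ring A.

**Step 2**
Reactants: 3; 4, 3-methylbut-2-enal (prenal)
Product: 5, N-[(2R)-2-hydroxy-2-(8-hydroxy-2,2-dimethyl-2H-chromen-6-yl)ethyl]-2-fluoro-4-methoxybenzamide
Conditions: prenal (2 equiv), pyridine (degassed), 110 °C, Ar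
Reagents that add atoms: 3-methylbut-2-enal (4), CC(C)=CC=O
Why: Phenol–enal [3+3] chromene annulation (ortho C-alkylation, dehydration to an o-quinone methide, oxa-6π electrocyclisation) should close on 4′-O/C5′, because C5′ is the only unhindered carbon ortho to a hydroxyl (C2′ is flanked by the side chain, C6′ is not ortho to OH); the metal-free, weakly basic medium avoids ionising or oxidising the carbinol, and no stereocentre is formed.

**Step 3**
Reactants: 5
Product: 6, (2R)-2-(8-hydroxy-2,2-dimethyl-2H-chromen-6-yl)-8-methoxy-3,4-dihydro-1,4-benzoxazepin-5(2H)-one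
Conditions: KOtBu (3.3 equiv), DMSO, 80 °C, Ar
Reagents that add atoms: none
Why: Intramolecular SNAr of the secondary alkoxide on the fluoride ortho to the amide carbonyl forms the aryl–O bond without breaking any bond at the stereocentre (retention); the 3′-phenoxide is meta to the side chain, so no quinone-methide pathway exists, and 4′-O is already capped as the chromene.

**Step 4**
Reactants: 6; 7, tert-butyl 2-methylbut-3-en-2-yl carbonate
Product: 8, (2R)-2-[2,2-dimethyl-8-(2-methylbut-3-en-2-yloxy)-2H-chromen-6-yl]-8-methoxy-3,4-dihydro-1,4-benzoxazepin-5(2H)-one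
Conditions: Pd(PPh3)4 (5 mol %), THF, 0 °C → rt
Reagents that add atoms: tert-butyl 2-methylbut-3-en-2-yl carbonate (7), C=CC(C)(C)OC(=O)OC(C)(C)C
Why: Decarboxylative Tsuji–Trost O-allylation gives the branched (tertiary) aryl ether kinetically; the phenol (pKa ≈ 10) is the only group deprotonated by the tert-butoxide released, so the lactam N–H is not allylated, and the ether serves as both phenol protection and latent prenyl group.

**Step 5**
Reactants: 8
Product: 9, (2R)-2-[2,2-dimethyl-8-(2-methylbut-3-en-2-yloxy)-2H-chromen-6-yl]-8-methoxy-2,3,4,5-tetrahydro-1,4-benzoxazepine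
Conditions: LiAlH4, THF, 60 °C
Reagents that add atoms: none
Why: LiAlH4 reduction of the lactam to the cyclic secondary amine leaves aryl ethers, the chromene alkene and the allyl ether untouched, and the [3,3] shift of the tert-allyl ether is negligible at 60 °C.

**Step 6**
Reactants: 9
Product: 10, (2S)-2-[2,2-dimethyl-8-(2-methylbut-3-en-2-yloxy)-2H-chromen-6-yl]-7-methoxychroman
Conditions: Ph2P(O)ONH2 (1.3 equiv), K2CO3, MeCN, rt; then nBu4NBF4, MeOH co-solvent, undivided cell, graphite(+)/Pt(−), +0.5 V vs Ag/AgCl (≈2.2 F mol⁻¹), 0 °C → rt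
Reagents that add atoms: none (the NH2 delivered by the aminating agent leaves with the ring nitrogen as N2)
Why: Proposed new method: anodic 2e⁻/2H⁺ oxidation of the in-situ N-amino amine (about +0.3–0.5 V, well below the >1.2 V needed to oxidise the alkoxyarenes, chromene or allyl ether) gives the 1,1-diazene, whose benzylic C5–N homolysis and N2 loss leave a 1,6-diradical that collapses to the C3–C4 bond, contracting the oxazepine to the chroman; slow electrogeneration keeps the diazene dilute (no tetrazene dimer), fragmentation to o-quinone methide plus styrene would cost ring-A aromaticity, and C2 is never a radical site, so configuration is retained; the closest known reactions are HgO oxidation of N-amino cyclic amines (Overberger-type ring contraction) and anomeric-amide nitrogen deletion of benzylic secondary amines, neither shown electrochemically nor on a benzoxazepine-to-flavan contraction.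

**Step 7**
Reactants: 10
Product: 12, kazinol B, via 11, (2S)-2-[8-hydroxy-2,2-dimethyl-7-(3-methylbut-2-enyl)-2H-chromen-6-yl]-7-methoxychroman (not isolated)
Conditions: DMF, 130 °C, 2 h; then NaSEt (6 equiv), 140 °C
Reagents that add atoms: none
Why: Aromatic Claisen rearrangement of the aryl 1,1-dimethylallyl ether to its only free ortho carbon (C2′) gives the 2′-prenyl phenol 11, then thiolate SN2 O-demethylation (added only after the Claisen, to avoid SN2′ loss of the allyl group) frees 7-OH; the chromene and prenyl groups are base-stable, and C2–O1 is a hindered secondary ether with 4′-O alkylated, so the stereocentre is not at risk.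

## Compound list

1 | (R)-norepinephrine | NC[C@H](O)c1ccc(O)c(O)c1 | starting material
2 | 2-fluoro-4-methoxybenzoic acid | COc1ccc(C(=O)O)c(F)c1 | starting material
3 | N-[(2R)-2-(3,4-dihydroxyphenyl)-2-hydroxyethyl]-2-fluoro-4-methoxybenzamide | COc1ccc(C(=O)NC[C@H](O)c2ccc(O)c(O)c2)c(F)c1 | intermediate
4 | 3-methylbut-2-enal (prenal) | CC(C)=CC=O | starting material
5 | N-[(2R)-2-hydroxy-2-(8-hydroxy-2,2-dimethyl-2H-chromen-6-yl)ethyl]-2-fluoro-4-methoxybenzamide | COc1ccc(C(=O)NC[C@H](O)c2cc3C=CC(C)(C)Oc3c(O)c2)c(F)c1 | intermediate
6 | (2R)-2-(8-hydroxy-2,2-dimethyl-2H-chromen-6-yl)-8-methoxy-3,4-dihydro-1,4-benzoxazepin-5(2H)-one | O=C1NC[C@@H](c2cc3C=CC(C)(C)Oc3c(O)c2)Oc2cc(OC)ccc12 | intermediate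
7 | tert-butyl 2-methylbut-3-en-2-yl carbonate | C=CC(C)(C)OC(=O)OC(C)(C)C | starting material
8 | (2R)-2-[2,2-dimethyl-8-(2-methylbut-3-en-2-yloxy)-2H-chromen-6-yl]-8-methoxy-3,4-dihydro-1,4-benzoxazepin-5(2H)-one | O=C1NC[C@@H](c2cc3C=CC(C)(C)Oc3c(OC(C)(C)C=C)c2)Oc2cc(OC)ccc12 | intermediate
9 | (2R)-2-[2,2-dimethyl-8-(2-methylbut-3-en-2-yloxy)-2H-chromen-6-yl]-8-methoxy-2,3,4,5-tetrahydro-1,4-benzoxazepine | C1NC[C@@H](c2cc3C=CC(C)(C)Oc3c(OC(C)(C)C=C)c2)Oc2cc(OC)ccc12 | intermediate
10 | (2S)-2-[2,2-dimethyl-8-(2-methylbut-3-en-2-yloxy)-2H-chromen-6-yl]-7-methoxychroman | C1C[C@@H](c2cc3C=CC(C)(C)Oc3c(OC(C)(C)C=C)c2)Oc2cc(OC)ccc12 | intermediate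
11 | (2S)-2-[8-hydroxy-2,2-dimethyl-7-(3-methylbut-2-enyl)-2H-chromen-6-yl]-7-methoxychroman (7-O-methylkazinol B) | C1C[C@@H](c2cc3C=CC(C)(C)Oc3c(O)c2CC=C(C)C)Oc2cc(OC)ccc12 | intermediate (not isolated)
12 | kazinol B, (2S)-2-[8-hydroxy-2,2-dimethyl-7-(3-methylbut-2-enyl)-2H-chromen-6-yl]chroman-7-ol | CC(C)=CCc1c([C@@H]2CCc3ccc(O)cc3O2)cc2c(c1O)OC(C)(C)C=C2 | target

## Summary

Total steps: 7. Longest linear sequence: 7 (from 1; compounds 2, 4 and 7 are purchased).

Steps most likely to fail:

1. **Step 6 (proposed anodic nitrogen deletion).** Risks are hydrazone or tetrazene formation, or diradical fragmentation and re-addition that erodes ee (check by chiral HPLC). Fallback with known chemistry and a different C3–C4 construction: run the B-ring steps on the N-trifluoroacetamide and release the amine; convert the amino alcohol to the (R)-aryl oxirane by exhaustive N-methylation and base; open it at CH2 with (2-bromo-4-methoxybenzyl)magnesium bromide/CuI; close the chroman by Cu-catalysed intramolecular O-arylation of the carbinol (retention).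

2. **Step 2 (prenal annulation of the free catechol).** The catechol ring is only phenol-like in nucleophilicity, and the p-hydroxybenzylic alcohol could partly racemise at 110 °C, so ee must be checked here. Fallback: switch from condensation to O-alkylation/[3,3]: mono-O-alkylate 3 with 3-chloro-3-methylbut-1-yne (DBU, cat. CuCl2, MeCN, 0 °C), then aryl propargyl Claisen (xylene, 140 °C). The two oxygens are not differentiated, so both pyran regioisomers form and are separated at this early, inexpensive stage.

3. **Step 3 (SNAr on a fluoroarene activated only by the deprotonated amide).** It may be sluggish. Fallback: switch to Cu-catalysed C–O coupling: start from 2-iodo-4-methoxybenzoic acid, install the tert-prenyl ether before ring closure, and close the seven-membered ring with CuI/1,10-phenanthroline, Cs2CO3, toluene, 70 °C.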